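**Retrosynthetic overview**
1. Both oxygen rings (spiro tetrahydrofuran and dihydrofuran) come last and together: anti Se/O addition of the 9α-hydroxyl across C13=C16 of a 3-furyl side chain, then C–Se to C–H.
2. The C11–C12 bond comes from a 9α,11-epoxide and a 3-furylmethyl Grignard reagent; the epoxide comes from the C9 ketone by methylenation and α-face epoxidation.
3. The 6β-oxygenated trans-decalin with a C9 ketone comes from a cis enedione by hydrogenation, epimerisation and C6-selective reduction.
4. Key disconnection: the enedione is the enantioselective Diels–Alder adduct of symmetric 2,6-dimethyl-1,4-benzoquinone (ring B, carrying both oxygens and the C8/C10 methyls) and 4-methylpenta-1,3-diene (ring A); the quinone comes from 2,6-dimethylphenol.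
5. Ring order: B (from the arene), then A (cycloaddition), then the two O-heterocycles in one dearomatising step.

Assumption: labdane numbering (C1–C20; α = face opposite the C10 methyl) is used for locants, and the R-catalyst of step 2 is taken to give the (4aR,8aS) adduct (if the sense is opposite, the S-catalyst is used with no other change).

**Route**

Step 1
Reactants: 1 2,6-dimethylphenol
Product: 2 2,6-dimethyl-1,4-benzoquinone
Conditions: O2 (1 atm), Co(salen) (5 mol %), DMF, 25 °C
Reagents that add atoms: dioxygen, O=O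
Why: Cobalt–salen/dioxygen oxidation of a 2,6-disubstituted phenol (oxidative dearomatisation) traps the phenoxyl radical at the free para position and gives the p-quinone; no stereocentre is formed.

Step 2
Reactants: 2 2,6-dimethyl-1,4-benzoquinone; 3 4-methylpenta-1,3-diene
Product: 4 (4aR,8aS)-2,5,5,8a-tetramethyl-4a,5,8,8a-tetrahydronaphthalene-1,4-dione
Conditions: 3 (4 equiv), (R)-3,3-diphenyl-1-(o-tolyl)tetrahydro-1H,3H-pyrrolo[1,2-c][1,3,2]oxazaborole (20 mol %), HNTf2 (18 mol %), CH2Cl2, −78 → −30 °C
Reagents that add atoms: none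
Why: Catalytic enantioselective Diels–Alder reaction (chiral oxazaborolidinium Lewis acid) that desymmetrises the quinone: the cation binds the more basic, unhindered C4 carbonyl next to C3–H, the unsubstituted diene terminus bonds to the methyl-bearing β-carbon (future C10, set as S by the shielded enone face) and the dimethylated terminus to C3 (future C5), with the cis ring fusion following from suprafacial addition.

Step 3
Reactants: 4 (4aR,8aS)-2,5,5,8a-tetramethyl-4a,5,8,8a-tetrahydronaphthalene-1,4-dione
Product: 6 (2R,4aS,8aS)-2,5,5,8a-tetramethyl-2,3,4a,5,6,7,8,8a-octahydronaphthalene-1,4-dione, via cis-fused dione 5 (not isolated)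
Conditions: H2 (1 atm), 10% Pd/C, EtOAc, 25 °C; filter; then NaOMe (0.3 equiv), MeOH, 25 °C
Reagents that add atoms: none
Why: Heterogeneous hydrogenation saturates the enedione and ring A alkenes, and enolate equilibration then epimerises C5 (α to the C6 ketone; axial protonation anti to the C10 methyl) to the trans ring fusion and C8 (α to the C9 ketone) to the equatorial 8α-methyl, both under thermodynamic control relative to fixed C10.

Step 4
Reactants: 6 (2R,4aS,8aS)-2,5,5,8a-tetramethyl-2,3,4a,5,6,7,8,8a-octahydronaphthalene-1,4-dione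
Product: 7 (2R,4R,4aS,8aS)-4-hydroxy-2,5,5,8a-tetramethyloctahydronaphthalen-1(2H)-one
Conditions: NaBH4 (0.5 equiv), MeOH/CH2Cl2 1:1, −40 → −20 °C
Reagents that add atoms: none
Why: Chemoselective borohydride reduction of the C6 ketone (the C9 ketone is flanked by quaternary C10 and the C8 methine) with hydride entering from the α-face, opposite the axial β-methyls on C4 and C10, which sets the axial 6β-hydroxyl (6R).

Step 5
Reactants: 7 (2R,4R,4aS,8aS)-4-hydroxy-2,5,5,8a-tetramethyloctahydronaphthalen-1(2H)-one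
Product: 8 (1R,3R,4aS,8aS)-3,4a,8,8-tetramethyl-4-methylidenedecahydronaphthalen-1-ol
Conditions: Ph3PCH3Br (4 equiv), KOt-Bu (4 equiv), toluene, 100 °C
Reagents that add atoms: methyltriphenylphosphonium bromide, C[P+](c1ccccc1)(c1ccccc1)c1ccccc1.[Br-]
Why: Wittig methylenation under hot, forcing conditions suited to hindered ketones; the hydroxyl rides through as its potassium alkoxide and the already thermodynamic C8 centre is not changed.

Step 6
Reactants: 8 (1R,3R,4aS,8aS)-3,4a,8,8-tetramethyl-4-methylidenedecahydronaphthalen-1-ol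
Product: 9 (1R,2R,4R,4aS,8aS)-2,5,5,8a-tetramethyloctahydro-2H-spiro[naphthalene-1,2′-oxiran]-4-ol
Conditions: DMDO (1.3 equiv, ca. 0.07 M in acetone), CH2Cl2, −20 → 0 °C
Reagents that add atoms: dimethyldioxirane, CC1(C)OO1
Why: Epoxidation of the exocyclic 9(11)-alkene from the α-face, anti to the adjacent axial 10β-methyl that blocks the β-face, places the new oxygen axial (9α, 9R) and leaves C11 equatorial.

Step 7
Reactants: 10 furan-3-ylmethanol
Product: 11 3-(chloromethyl)furan
Conditions: SOCl2 (1.1 equiv), pyridine (1.2 equiv), Et2O, 0 °C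
Reagents that add atoms: thionyl chloride, O=S(Cl)Cl
Why: Chlorodehydroxylation of a primary furylmethyl alcohol through its chlorosulfite (nucleophilic substitution) under buffered conditions; the labile chloride is used at once.

Step 8
Reactants: 9 (1R,2R,4R,4aS,8aS)-2,5,5,8a-tetramethyloctahydro-2H-spiro[naphthalene-1,2′-oxiran]-4-ol; 11 3-(chloromethyl)furan
Product: 13 (1R,2R,4R,4aS,8aS)-1-[2-(furan-3-yl)ethyl]-2,5,5,8a-tetramethyldecahydronaphthalene-1,4-diol, via 3-furylmethylmagnesium chloride 12 (not isolated)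
Conditions: 11 (3 equiv), Mg, THF, 0 °C; then 9, CuBr·SMe2 (10 mol %), THF, −30 → 25 °C; aq NH4Cl
Reagents that add atoms: none
Why: Copper-catalysed Grignard opening of a 2,2-disubstituted epoxide at its primary carbon (SN2 at C11, forming C11–C12) leaves the C9–O bond untouched, so the 9α-hydroxyl and β-equatorial side chain are inherited from 9.

Step 9
Reactants: 13 (1R,2R,4R,4aS,8aS)-1-[2-(furan-3-yl)ethyl]-2,5,5,8a-tetramethyldecahydronaphthalene-1,4-diol
Product: 14 (1R,3R,4R,4aS,8aS)-4-[2-(furan-3-yl)ethyl]-4-hydroxy-3,4a,8,8-tetramethyldecahydronaphthalen-1-yl acetate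
Conditions: Ac2O (5 equiv), DMAP (0.2 equiv), pyridine, 50 °C
Reagents that add atoms: acetic anhydride, CC(=O)OC(C)=O
Why: DMAP-catalysed acylation esterifies the hindered axial secondary 6β-hydroxyl while the tertiary 9α-hydroxyl is inert; no stereocentre changes.

Step 10
Reactants: 14 (1R,3R,4R,4aS,8aS)-4-[2-(furan-3-yl)ethyl]-4-hydroxy-3,4a,8,8-tetramethyldecahydronaphthalen-1-yl acetate
Product: 15 (5S,6R,8R,9R,10S,13R,16S)-16-(phenylselanyl)-9,13:15,16-diepoxylabd-14-en-6-yl acetate
Conditions: PhSeCl (1.1 equiv), 2,6-di-tert-butyl-4-methylpyridine (1.5 equiv), CH2Cl2, −78 °C; aq NaHCO3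
Reagents that add atoms: benzeneselenenyl chloride, Cl[Se]c1ccccc1
Why: Proposed new method: PhSe+ adds to the furan at C16 (the α-carbon next to the alkyl group, the usual site of electrophilic attack on 3-alkylfurans) and the resulting 2H-furanium ion is captured at C13 by the axial 9α-hydroxyl in a 5-exo closure before it loses a proton, giving anti O/Se addition across C13=C16 (16S) with the C14=C15 enol ether retained, the closest known reaction types being selenoetherification of alkenes and the dearomatising 2,5-dialkoxylation of furans by halogen electrophiles; C13 is set here with little intrinsic bias (C16 lies over C8 in the 13R isomer and over C10 in the 13S isomer), so 13R-15 is taken by chromatography and the 13S isomer is returned to 14 by deselenation and trace-acid rearomatisation.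

Step 11
Reactants: 15 (5S,6R,8R,9R,10S,13R,16S)-16-(phenylselanyl)-9,13:15,16-diepoxylabd-14-en-6-yl acetate
Product: 16 (5S,6R,8R,9R,10S,13R)-9,13:15,16-diepoxylabd-14-en-6-yl acetate
Conditions: Bu3SnH (1.5 equiv), Et3B (0.2 equiv), air, toluene (0.5 vol % Et3N), 0 → 25 °C
Reagents that add atoms: none
Why: Radical chain reduction of the O,Se-acetal (homolytic C–Se cleavage, then hydrogen transfer from the tin hydride to the α-oxy C16 radical) under neutral conditions replaces selenium by hydrogen, removes the C16 stereocentre and leaves the acid-labile spiro enol ether, the acetate and C13 untouched.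

**Compound list**

1 | 2,6-dimethylphenol | Cc1cccc(C)c1O | starting material
2 | 2,6-dimethyl-1,4-benzoquinone | CC1=CC(=O)C=C(C)C1=O | intermediate
3 | 4-methylpenta-1,3-diene | CC(C)=CC=C | starting material
4 | (4aR,8aS)-2,5,5,8a-tetramethyl-4a,5,8,8a-tetrahydronaphthalene-1,4-dione (cis-fused; angular H and CH3 cis) | O=C1C=C(C)C(=O)[C@@]2(C)CC=CC(C)(C)[C@@H]12 | intermediate
5 | (2R,4aR,8aS)-2,5,5,8a-tetramethyl-2,3,4a,5,6,7,8,8a-octahydronaphthalene-1,4-dione (cis-fused; major C2 epimer shown, both converge) | O=C1C[C@@H](C)C(=O)[C@@]2(C)CCCC(C)(C)[C@@H]12 | intermediate (not isolated)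
6 | (2R,4aS,8aS)-2,5,5,8a-tetramethyl-2,3,4a,5,6,7,8,8a-octahydronaphthalene-1,4-dione (trans-fused; equatorial 2-CH3) | O=C1C[C@@H](C)C(=O)[C@@]2(C)CCCC(C)(C)[C@H]12 | intermediate
7 | (2R,4R,4aS,8aS)-4-hydroxy-2,5,5,8a-tetramethyloctahydronaphthalen-1(2H)-one (axial OH cis to the angular CH3; labdane 6β-ol 9-one) | O[C@@H]1C[C@@H](C)C(=O)[C@@]2(C)CCCC(C)(C)[C@H]12 | intermediate
8 | (1R,3R,4aS,8aS)-3,4a,8,8-tetramethyl-4-methylidenedecahydronaphthalen-1-ol | O[C@@H]1C[C@@H](C)C(=C)[C@@]2(C)CCCC(C)(C)[C@H]12 | intermediate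
9 | (1R,2R,4R,4aS,8aS)-2,5,5,8a-tetramethyloctahydro-2H-spiro[naphthalene-1,2′-oxiran]-4-ol (9α,11-epoxide; O trans to the angular CH3) | O[C@@H]1C[C@@H](C)[C@]2(CO2)[C@@]3(C)CCCC(C)(C)[C@H]13 | intermediate
10 | furan-3-ylmethanol | OCc1ccoc1 | starting material
11 | 3-(chloromethyl)furan | ClCc1ccoc1 | intermediate
12 | (furan-3-ylmethyl)magnesium chloride | Cl[Mg]Cc1ccoc1 | intermediate (not isolated)
13 | (1R,2R,4R,4aS,8aS)-1-[2-(furan-3-yl)ethyl]-2,5,5,8a-tetramethyldecahydronaphthalene-1,4-diol (15,16-epoxylabda-13(16),14-diene-6β,9α-diol) | O[C@@H]1C[C@@H](C)[C@](O)(CCc2ccoc2)[C@@]3(C)CCCC(C)(C)[C@H]13 | intermediate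
14 | (1R,3R,4R,4aS,8aS)-4-[2-(furan-3-yl)ethyl]-4-hydroxy-3,4a,8,8-tetramethyldecahydronaphthalen-1-yl acetate (6β-acetate of 13) | CC(=O)O[C@@H]1C[C@@H](C)[C@](O)(CCc2ccoc2)[C@@]3(C)CCCC(C)(C)[C@H]13 | intermediate
15 | (5S,6R,8R,9R,10S,13R,16S)-16-(phenylselanyl)-9,13:15,16-diepoxylabd-14-en-6-yl acetate (SePh trans to O9 on the dihydrofuran) | CC(=O)O[C@@H]1C[C@@H](C)[C@]2(CC[C@]3(C=CO[C@H]3[Se]c4ccccc4)O2)[C@@]5(C)CCCC(C)(C)[C@H]15 | intermediate
16 | (5S,6R,8R,9R,10S,13R)-9,13:15,16-diepoxylabd-14-en-6-yl acetate (CNP0242014.1) | CC(=O)O[C@@H]1C[C@@H](C)[C@]2(CC[C@]3(C=COC3)O2)[C@@]2(C)CCCC(C)(C)[C@H]12 | target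

**Step count**

Total: 11 steps. Longest linear sequence: 10 steps (steps 1–6 and 8–11, from 1 to 16); step 7 is a one-step side branch.

**Three steps most likely to fail**

Step 2 (Diels–Alder). The Z-methyl of diene 3 disfavours the s-cis geometry, and the strong Lewis acid may oligomerise the diene. Fallback, from 2 back to 6: quinone 2 is combined under the same catalyst with allylidenecyclopropane F1 (Wittig reaction of cyclopropyltriphenylphosphonium bromide with acrolein), whose tied-back terminus reaches the s-cis geometry easily, giving the spiro adduct F2. Hydrogenation over PtO2 in AcOH saturates both alkenes and cleaves the three-membered ring at its unsubstituted CH2–CH2 bond to reveal the gem-dimethyl group, and the base equilibration of step 3 then gives 6.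

Step 8 (epoxide opening). C11 is neopentyl-like, magnesium halide may rearrange the epoxide to an aldehyde, and the furylmethyl Grignard can react through furan C2. Fallback, from 8 (with 11) back to 13, making the C11–C12 bond by olefination instead of SN2: alkene 8 is dihydroxylated from the α-face (OsO4 cat., NMO) to the 6β,9α,11-triol F3, and the primary hydroxyl is oxidised selectively (TEMPO, PhI(OAc)2) to the 9α-hydroxy aldehyde F4. Wittig reaction with the ylide of (furan-3-ylmethyl)triphenylphosphonium chloride F5 (from 11 and PPh3; LiHMDS, THF) gives the 11-ene F6, and diimide (2-nitrobenzenesulfonyl hydrazide, Et3N) saturates C11=C12 without touching the furan, giving 13.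

Step 10 (dearomatising selenoetherification). It is unprecedented on a furan; selenium may attack C15 (leading to a six-membered acetal), the cation may simply lose a proton, and C13 selectivity is expected to be low. Fallback, from 13 back to 16, using conjugate addition instead of electrophilic dearomatisation: photo-oxygenation (O2, hν, rose bengal, i-Pr2NEt, CH2Cl2, −78 °C) turns the furan into the γ-hydroxybutenolide F7, and NaBH4 reduces it to the 13-en-15,16-olide F8. DBU in THF adds the 9α-hydroxyl to C13 by reversible oxa-Michael addition to give the spirolactone F9 (13-epimers separated, the unwanted one re-equilibrated with DBU). i-Bu2AlH (−78 °C) gives the lactol F10, MsCl/Et3N dehydrates it to the enol ether F11, and acetylation as in step 9 gives 16.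

**Further compounds**

F1 | step 2 | allylidenecyclopropane | C=CC=C1CC1
F2 | step 2 | (4a′R,8a′S)-2′,8a′-dimethyl-4a′,8′-dihydro-1′H-spiro[cyclopropane-1,5′-naphthalene]-1′,4′(8a′H)-dione | O=C1C=C(C)C(=O)[C@@]2(C)CC=CC3(CC3)[C@@H]12
F3 | step 8 | 12,13,14,15,16-pentanorlabdane-6β,9α,11-triol | O[C@@H]1C[C@@H](C)[C@](O)(CO)[C@@]2(C)CCCC(C)(C)[C@H]12
F4 | step 8 | 6β,9α-dihydroxy-12,13,14,15,16-pentanorlabdan-11-al | O[C@@H]1C[C@@H](C)[C@](O)(C=O)[C@@]2(C)CCCC(C)(C)[C@H]12
F5 | step 8 | (furan-3-ylmethyl)triphenylphosphonium chloride | [Cl-].c1ccc(cc1)[P+](Cc1ccoc1)(c1ccccc1)c1ccccc1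
F6 | step 8 | 15,16-epoxylabda-11,13(16),14-triene-6β,9α-diol (E/Z mixture) | O[C@@H]1C[C@@H](C)[C@](O)(C=Cc2ccoc2)[C@@]3(C)CCCC(C)(C)[C@H]13
F7 | step 10 | 6β,9α,16-trihydroxylabd-13-en-15,16-olide (C16 epimers) | O[C@@H]1C[C@@H](C)[C@](O)(CCC2=CC(=O)OC2O)[C@@]3(C)CCCC(C)(C)[C@H]13
F8 | step 10 | 6β,9α-dihydroxylabd-13-en-15,16-olide | O[C@@H]1C[C@@H](C)[C@](O)(CCC2=CC(=O)OC2)[C@@]3(C)CCCC(C)(C)[C@H]13
F9 | step 10 | (13R)-6β-hydroxy-9α,13-epoxylabdan-15,16-olide | O[C@@H]1C[C@@H](C)[C@]2(CC[C@]3(CC(=O)OC3)O2)[C@@]4(C)CCCC(C)(C)[C@H]14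
F10 | step 10 | (13R)-9α,13:15,16-diepoxylabdane-6β,15-diol (C15 anomers) | O[C@@H]1C[C@@H](C)[C@]2(CC[C@]3(CC(O)OC3)O2)[C@@]4(C)CCCC(C)(C)[C@H]14
F11 | step 10 | (13R)-9α,13:15,16-diepoxylabd-14-en-6β-ol | O[C@@H]1C[C@@H](C)[C@]2(CC[C@]3(C=COC3)O2)[C@@]4(C)CCCC(C)(C)[C@H]14
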